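**Plan**
1. Cuts: C-13=C-14 (ring-closing metathesis) and C-11–C-12 (allylation) lead back to a bicyclic C-11 aldehyde; C-4–C-18 is cut next (enolate methylation). Then C-5–C-10 and C-2–C-3 are cut together (Michael–Claisen annulation), which opens ring B and ring A to an acyclic keto alkylidene malonate. This chain is cut at C-4=C-5 (Knoevenagel), C-1–C-2 (MeLi), C-10–C-20 (MeI) and C-8–C-9 (conjugate addition to furan-2(5H)-one).
2. Enabling feature: C-4 of ring A carries two oxygenated carbons (C-3 and C-19). C-3/C-4/C-19 can therefore be a malonate and C-4=C-5 an alkylidene malonate, electrophilic at C-5 and at C-3. Its partner C-10–C-1–C-2 is an α-branched methyl ketone (temporary C-1 carbonyl), nucleophilic first at C-10, then at C-2.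
3. Forward: the chain is built on the butenolide; ring B and then ring A close in one operation (step 8). The C-1 oxygen is tied to O-11 as a cyclic enol ether, which tells the two carbonyls of the dione apart, and is then removed reductively. The side-chain butenolide is made last.
4. Stereochemistry: C-9 from the rhodium/(S)-BINAP addition; C-10 and C-5 from the chair transition state of the Michael step (relayed from C-9); C-4 from methylation anti to CH3-20; C-3 from axial hydride delivery; C-11 from Felkin–Anh addition.

Key step: step 8

Remark: the decalin compounds are described with labdane numbering (ring A: C-1 to C-5 and C-10; ring B: C-5 to C-10; C-11 on C-9; C-17 the methylidene carbon on C-8; C-18 and C-19 on C-4; C-20 the methyl on C-10).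
Assumption: the sense of induction in step 3 is taken from rhodium/BINAP additions to cyclic enones and unsaturated lactones; if it proved opposite, the enantiomeric ligand would be used.

**Step 1**
Reactants: 1 2-(2-bromoethyl)-1,3-dioxolane; 2 lithium acetylide–ethylenediamine complex
Product: 3 2-(but-3-yn-1-yl)-1,3-dioxolane
Conditions: DMSO, 15 → 23 °C
Reagents that add atoms: none
Why: SN2 alkylation of the acetylide by the primary bromide (acetylide alkylation) should give the terminal alkyne; no stereocentre is formed.

**Step 2**
Reactants: 3 2-(but-3-yn-1-yl)-1,3-dioxolane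
Product: 5 2-[4-(1,3-dioxolan-2-yl)but-1-en-2-yl]-4,4,5,5-tetramethyl-1,3,2-dioxaborolane, via alkenylalane 4 (not isolated)
Conditions: NiCl2(dppp) (3 mol %; dppp = 1,3-bis(diphenylphosphino)propane), i-Bu2AlH (1.3 equiv), THF, 0 → 22 °C; then MeOBpin, 0 → 80 °C
Reagents that add atoms: 2-methoxy-4,4,5,5-tetramethyl-1,3,2-dioxaborolane, COB1OC(C)(C)C(C)(C)O1
Why: nickel-catalysed Markovnikov hydroalumination of the terminal alkyne puts aluminium on the internal carbon, and aluminium-to-boron exchange with the borate ester should give the 1,1-disubstituted alkenylboronate; the dioxolane should be inert to the hydride in THF at this temperature.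

**Step 3**
Reactants: 5 2-[4-(1,3-dioxolan-2-yl)but-1-en-2-yl]-4,4,5,5-tetramethyl-1,3,2-dioxaborolane; 6 furan-2(5H)-one
Product: 7 (4S)-4-[4-(1,3-dioxolan-2-yl)but-1-en-2-yl]oxolan-2-one
Conditions: [Rh(OH)(cod)]2 (2.5 mol %; cod = 1,5-cyclooctadiene), (S)-BINAP (6 mol %), KOH (0.2 equiv), 1,4-dioxane/H2O (10:1), 50 °C
Reagents that add atoms: none
Why: the Hayashi–Miyaura rhodium-catalysed asymmetric 1,4-addition of the alkenylboron reagent to the butenolide should form the C-8–C-9 bond and set C-9, the (S)-ligand being expected to give the (4S)-lactone by analogy with additions to cyclic enones and lactones.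

**Step 4**
Reactants: 7 (4S)-4-[4-(1,3-dioxolan-2-yl)but-1-en-2-yl]oxolan-2-one
Product: 8 (3R,4S)-4-[4-(1,3-dioxolan-2-yl)but-1-en-2-yl]-3-methyloxolan-2-one (trans)
Conditions: LiN(i-Pr)2, THF, −78 °C; then MeI, −78 → −40 °C
Reagents that add atoms: iodomethane, CI
Why: alkylation of the lactone lithium enolate anti to the neighbouring substituent (enolate alkylation) should give the trans lactone; this centre (C-10) becomes trigonal again in step 8, so its configuration does not matter.

**Step 5**
Reactants: 8 (3R,4S)-4-[4-(1,3-dioxolan-2-yl)but-1-en-2-yl]-3-methyloxolan-2-one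
Product: 9 (3R,4S)-7-(1,3-dioxolan-2-yl)-4-(hydroxymethyl)-3-methyl-5-methylideneheptan-2-one
Conditions: MeLi (1.05 equiv), THF, −78 °C; then NH4Cl (aq)
Reagents that add atoms: methyllithium, [Li]C
Why: mono-addition of an organolithium to a γ-lactone gives a lithium hemiketal alkoxide that should be stable at −78 °C and collapse on work-up to the γ-hydroxy methyl ketone.

**Step 6**
Reactants: 9 (3R,4S)-7-(1,3-dioxolan-2-yl)-4-(hydroxymethyl)-3-methyl-5-methylideneheptan-2-one
Product: 10 (5S,6R)-5-(hydroxymethyl)-6-methyl-4-methylidene-7-oxooctanal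
Conditions: AcOH/H2O/THF (3:1:1), 45 °C
Reagents that add atoms: water, O
Why: acid-catalysed acetal hydrolysis should unmask the aldehyde while the ketone, the primary alcohol and the 1,1-disubstituted alkene survive the mild aqueous acid.

**Step 7**
Reactants: 10 (5S,6R)-5-(hydroxymethyl)-6-methyl-4-methylidene-7-oxooctanal; 11 dimethyl malonate
Product: 12 dimethyl 2-[(5S,6R)-5-(hydroxymethyl)-6-methyl-4-methylidene-7-oxooctylidene]propanedioate
Conditions: piperidine (10 mol %), AcOH (10 mol %), 4 Å molecular sieves, CH2Cl2, 23 °C
Reagents that add atoms: none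
Why: Knoevenagel condensation of the aldehyde, which is far more electrophilic than the methyl ketone, with dimethyl malonate should give the alkylidene malonate.

**Step 8**
Reactants: 12 dimethyl 2-[(5S,6R)-5-(hydroxymethyl)-6-methyl-4-methylidene-7-oxooctylidene]propanedioate
Product: 14 methyl 5-(hydroxymethyl)-4a-methyl-6-methylidene-2,4-dioxodecahydronaphthalene-1-carboxylate (trans-fused hydroxy dione; labdane numbering 1,3-dioxo), via cyclohexyl malonate 13 (not isolated)
Conditions: NaOMe (2.5 equiv), MeOH (0.02 M), 23 → 55 °C; then AcOH, 0 °C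
Reagents that add atoms: none
Why: Methoxide reversibly forms the more substituted ketone enolate at C-10, which adds to C-5 of the alkylidene malonate (6-(enolexo)-exo-trig Michael addition, ring B), and the methyl ketone enolate at C-2 then acylates one malonate ester at C-3 with loss of methoxide (6-(enolendo)-exo-trig Claisen condensation, ring A), the stabilised dione enolate being the thermodynamic sink. The closest known reaction type is the Michael–Claisen annulation of a ketone with a malonate-derived acceptor that gives cyclohexane-1,3-diones (the dimedone synthesis), run here within one molecule so that two rings close. C-10 is controlled by the C-9 stereocentre: in the chair transition state with CH2OH-11 equatorial, allylic 1,3-strain should place the enolate carbon C-1 equatorial and the C-20 methyl axial, cis to C-11. C-5 follows from the equatorial position of the forming malonyl substituent, which puts H-5 trans to the C-20 methyl and leads to the trans-fused Claisen closure, while C-4 stays epimerisable and is fixed in step 10. The step needs selection between the C-10 and C-2 enolates and between the Michael addition and other anionic pathways, and ring size should secure both, since attack of C-2 on C-5 or on an ester before the Michael step would need eight- and ten-membered rings, while deconjugation of the acceptor and alkoxide addition to it are reversible.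

**Step 9**
Reactants: 14 methyl 5-(hydroxymethyl)-4a-methyl-6-methylidene-2,4-dioxodecahydronaphthalene-1-carboxylate
Product: 15 tricyclic vinylogous ester (cyclic enol ether of 14: O-11 bonded to C-1 with C-1=C-2–C-3=O; H-4 retained)
Conditions: PPTS (10 mol %), 4 Å molecular sieves, PhMe, 50 °C
Reagents that add atoms: none
Why: acid-catalysed condensation of the C-11 hydroxyl with a carbonyl of the 1,3-dione (vinylogous ester formation) can close a five-membered ring only at C-1, so the two carbonyl groups are told apart without a protecting group.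

**Step 10**
Reactants: 15 tricyclic vinylogous ester
Product: 16 C-4 methylated tricyclic vinylogous ester (CH3-18 trans and CO2Me-19 cis to CH3-20)
Conditions: NaH, THF, 0 °C; then MeI, 0 → 23 °C
Reagents that add atoms: iodomethane, CI
Why: C-alkylation of the β-keto ester enolate should occur at C-4 from the face opposite the axial C-20 methyl (enolate alkylation, as in related 3-oxo-4-carboxylate decalins), which sets the quaternary C-4.

**Step 11**
Reactants: 16 C-4 methylated tricyclic vinylogous ester
Product: 18 methyl 5-(hydroxymethyl)-1,4a-dimethyl-6-methylidene-2-oxodecahydronaphthalene-1-carboxylate (labdane numbering: 3-oxo, 11-hydroxy, 19-ester), via enone 17 (not isolated)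
Conditions: Li (5 equiv), NH3 (l)/THF, −78 °C, 20 min; then NH4Cl (s)
Reagents that add atoms: none
Why: dissolving-metal reduction of the β-alkoxy enone (Birch-type reduction of a vinylogous ester) should give an enolate that expels the C-11 alkoxide, and the resulting enone is reduced again to the C-3 ketone enolate; this removes the helper oxygen from C-1 and frees the C-11 hydroxyl while the isolated alkene is left alone.

**Step 12**
Reactants: 18 methyl 5-(hydroxymethyl)-1,4a-dimethyl-6-methylidene-2-oxodecahydronaphthalene-1-carboxylate
Product: 19 1,5-bis(hydroxymethyl)-1,4a-dimethyl-6-methylidenedecahydronaphthalen-2-ol (labdane numbering: 3,11,19-triol; 3-OH equatorial and cis to C-19)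
Conditions: LiAlH4, THF, 0 → 23 °C; then H2O, NaOH (aq)
Reagents that add atoms: none
Why: hydride reduction converts the ester into the C-19 carbinol and reduces the C-3 ketone by axial delivery from the face opposite the axial C-19 and C-20 groups, which should give the equatorial 3-hydroxyl.

**Step 13**
Reactants: 19 labdane-numbered 3,11,19-triol
Product: 20 3,19-O-isopropylidene acetal of 19 with free 11-hydroxyl
Conditions: Me2C(OMe)2, PPTS (5 mol %), acetone, 23 °C; then MeOH, 0 °C, 10 min
Reagents that add atoms: 2,2-dimethoxypropane, COC(C)(C)OC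
Why: acid-catalysed transketalisation should form the six-membered acetonide of the 1,3-diol (C-3/C-19), and the labile mixed ketal at the primary C-11 hydroxyl is cleaved again by the brief methanolysis.

**Step 14**
Reactants: 20 3,19-O-isopropylidene acetal with free 11-hydroxyl
Product: 21 the corresponding C-11 aldehyde
Conditions: Dess–Martin periodinane, NaHCO3, CH2Cl2, 0 → 23 °C
Reagents that add atoms: none
Why: Dess–Martin oxidation under buffered conditions should give the aldehyde without epimerisation at C-9 or migration of the exocyclic double bond into conjugation.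

**Step 15**
Reactants: 22 2-(bromomethyl)prop-2-enoic acid; 23 prop-2-en-1-ol
Product: 24 prop-2-en-1-yl 2-(bromomethyl)prop-2-enoate
Conditions: p-TsOH·H2O (5 mol %), cyclohexane, reflux (Dean–Stark)
Reagents that add atoms: none
Why: Fischer esterification with azeotropic removal of water should give the allyl ester.

**Step 16**
Reactants: 21 C-11 aldehyde; 24 prop-2-en-1-yl 2-(bromomethyl)prop-2-enoate
Product: 25 prop-2-en-1-yl (4R)-4-hydroxy-2-methylidene-4-(3,19-O-isopropylidene bicyclic core)butanoate (11R in labdane numbering)
Conditions: In powder (1.5 equiv), THF/H2O (1:1), 23 °C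
Reagents that add atoms: none
Why: indium-mediated Barbier allylation adds the 2-(alkoxycarbonyl)allyl unit to the aldehyde, and Felkin–Anh attack anti to the quaternary C-10 with the C-8 alkene carbon inside should give the (11R)-alcohol.

**Step 17**
Reactants: 25 (11R)-hydroxy allyl ester
Product: 26 14-deoxy-11-hydroxyandrographolide 3,19-acetonide
Conditions: second-generation Grubbs catalyst (5 mol %), CH2Cl2 (0.005 M), 40 °C
Reagents that add atoms: none
Why: ring-closing metathesis of the allyl ester with the acrylate double bond should close the α-substituted butenolide with loss of ethene, the hindered 1,1-disubstituted exocyclic alkene on ring B being left alone.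

**Step 18**
Reactants: 26 14-deoxy-11-hydroxyandrographolide 3,19-acetonide
Product: 27 14-deoxy-11-hydroxyandrographolide
Conditions: AcOH/H2O (4:1), 23 °C
Reagents that add atoms: none
Why: mild aqueous acid should hydrolyse the acetonide (acetal hydrolysis) to the 3,19-diol without affecting the butenolide or the exocyclic alkene.

**Compound list**
1 | 2-(2-bromoethyl)-1,3-dioxolane | BrCCC1OCCO1 | starting material
2 | lithium acetylide–ethylenediamine complex | [Li+].[C-]#C.NCCN | starting material
3 | 2-(but-3-yn-1-yl)-1,3-dioxolane | C#CCCC1OCCO1 | intermediate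
4 | diisobutyl[4-(1,3-dioxolan-2-yl)but-1-en-2-yl]alane (formed in the flask, not isolated) | C=C(CCC1OCCO1)[Al](CC(C)C)CC(C)C | intermediate
5 | 2-[4-(1,3-dioxolan-2-yl)but-1-en-2-yl]-4,4,5,5-tetramethyl-1,3,2-dioxaborolane | C=C(CCC1OCCO1)B1OC(C)(C)C(C)(C)O1 | intermediate
6 | furan-2(5H)-one | O=C1OCC=C1 | starting material
7 | (4S)-4-[4-(1,3-dioxolan-2-yl)but-1-en-2-yl]oxolan-2-one | O=C1C[C@@H](C(=C)CCC2OCCO2)CO1 | intermediate
8 | (3R,4S)-4-[4-(1,3-dioxolan-2-yl)but-1-en-2-yl]-3-methyloxolan-2-one (trans) | C[C@@H]1[C@@H](C(=C)CCC2OCCO2)COC1=O | intermediate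
9 | (3R,4S)-7-(1,3-dioxolan-2-yl)-4-(hydroxymethyl)-3-methyl-5-methylideneheptan-2-one | CC(=O)[C@H](C)[C@H](CO)C(=C)CCC1OCCO1 | intermediate
10 | (5S,6R)-5-(hydroxymethyl)-6-methyl-4-methylidene-7-oxooctanal | CC(=O)[C@H](C)[C@H](CO)C(=C)CCC=O | intermediate
11 | dimethyl malonate | COC(=O)CC(=O)OC | starting material
12 | dimethyl 2-[(5S,6R)-5-(hydroxymethyl)-6-methyl-4-methylidene-7-oxooctylidene]propanedioate | CC(=O)[C@H](C)[C@H](CO)C(=C)CCC=C(C(=O)OC)C(=O)OC | intermediate
13 | dimethyl 2-[2-acetyl-3-(hydroxymethyl)-2-methyl-4-methylidenecyclohexyl]propanedioate; ring B closed, acetyl and malonyl groups trans, ring methyl cis to CH2OH (formed in the flask, not isolated) | C=C1CC[C@H](C(C(=O)OC)C(=O)OC)[C@@](C)(C(C)=O)[C@@H]1CO | intermediate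
14 | methyl 5-(hydroxymethyl)-4a-methyl-6-methylidene-2,4-dioxodecahydronaphthalene-1-carboxylate; trans-fused, H-5 trans and CH2OH-11 cis to CH3-20, C-4 epimerisable and drawn with the equatorial ester | C=C1CC[C@@H]2[C@@H](C(=O)OC)C(=O)CC(=O)[C@@]2(C)[C@@H]1CO | intermediate
15 | tricyclic vinylogous ester: cyclic enol ether of 14 with O-11 bonded to C-1, C-1=C-2–C-3=O, CO2Me on C-4 | C=C1CC[C@@H]2[C@@H](C(=O)OC)C(=O)C=C3OC[C@H]1[C@@]23C | intermediate
16 | C-4 methylated tricyclic vinylogous ester: CH3-18 trans and CO2Me-19 cis to CH3-20 | C=C1CC[C@@H]2[C@](C)(C(=O)OC)C(=O)C=C3OC[C@H]1[C@@]23C | intermediate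
17 | methyl 5-(hydroxymethyl)-1,4a-dimethyl-6-methylidene-2-oxo-1,2,4a,5,6,7,8,8a-octahydronaphthalene-1-carboxylate; C-1=C-2 enone in labdane numbering (formed in the flask, not isolated) | C=C1CC[C@@H]2[C@](C)(C(=O)OC)C(=O)C=C[C@@]2(C)[C@@H]1CO | intermediate
18 | methyl 5-(hydroxymethyl)-1,4a-dimethyl-6-methylidene-2-oxodecahydronaphthalene-1-carboxylate; labdane numbering 3-oxo, 11-hydroxy, 19-ester | C=C1CC[C@@H]2[C@](C)(C(=O)OC)C(=O)CC[C@@]2(C)[C@@H]1CO | intermediate
19 | 1,5-bis(hydroxymethyl)-1,4a-dimethyl-6-methylidenedecahydronaphthalen-2-ol; labdane numbering 3,11,19-triol, 3-OH equatorial and cis to C-19 | C=C1CC[C@@H]2[C@](C)(CO)[C@H](O)CC[C@@]2(C)[C@@H]1CO | intermediate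
20 | 3,19-O-isopropylidene acetal of 19 with free 11-hydroxyl | C=C1CC[C@@H]2[C@]3(C)COC(C)(C)O[C@@H]3CC[C@@]2(C)[C@@H]1CO | intermediate
21 | C-11 aldehyde of 20 (3,19-O-isopropylidene acetal) | C=C1CC[C@@H]2[C@]3(C)COC(C)(C)O[C@@H]3CC[C@@]2(C)[C@@H]1C=O | intermediate
22 | 2-(bromomethyl)prop-2-enoic acid | OC(=O)C(=C)CBr | starting material
23 | prop-2-en-1-ol (allyl alcohol) | C=CCO | starting material
24 | prop-2-en-1-yl 2-(bromomethyl)prop-2-enoate | C=CCOC(=O)C(=C)CBr | intermediate
25 | prop-2-en-1-yl (4R)-4-hydroxy-2-methylidene-4-(3,19-O-isopropylidene bicyclic core)butanoate; 11R in labdane numbering | C=C1CC[C@@H]2[C@]3(C)COC(C)(C)O[C@@H]3CC[C@@]2(C)[C@@H]1[C@H](O)CC(=C)C(=O)OCC=C | intermediate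
26 | 14-deoxy-11-hydroxyandrographolide 3,19-acetonide | C=C1CC[C@@H]2[C@]3(C)COC(C)(C)O[C@@H]3CC[C@@]2(C)[C@@H]1[C@H](O)CC1=CCOC1=O | intermediate
27 | 14-deoxy-11-hydroxyandrographolide | C=C1CC[C@@H]2[C@](C)(CO)[C@H](O)CC[C@@]2(C)[C@@H]1[C@H](O)CC1=CCOC1=O | target

**Totals and risks**
Total step count: 18. Longest linear sequence: 17 steps (steps 1–14 and 16–18).

The three steps most likely to fail are steps 8, 11 and 16.

Step 8: unproductive equilibria (deconjugation of the alkylidene malonate, addition of methoxide or of the C-11 alkoxide to it) may outrun the Michael addition, or the facial selectivity at C-10 may be poor. The fallback makes the two bonds one after the other under Lewis-acid control. It sets out from 12, which would be converted with Me3SiCl, NaI and Et3N in MeCN into the bis(trimethylsilyl) derivative F1 (thermodynamic C-10 enol silane and C-11 silyl ether). An intramolecular Mukaiyama–Michael addition (TiCl4, CH2Cl2, −78 °C; aqueous work-up) should then give 13, now isolated, and the Claisen condensation alone (NaOMe, MeOH) should close ring A. The fallback returns to the route at 14.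

Step 11: the methyl ester may be over-reduced, or the C-1–O bond may be cleaved incompletely, under the dissolving-metal conditions. The fallback removes the C-1 oxygen as a ketone instead. It sets out from 16, which would be reduced with LiAlH4 to the allylic diol F2 (3-hydroxyl cis to C-19, enol ether intact) and protected with 2,2-dimethoxypropane/PPTS as the acetonide F3. Hydrolysis of the enol ether with oxalic acid in wet THF should give the C-1 ketone F4 with the C-11 hydroxyl free. Wolff–Kishner reduction under Huang–Minlon conditions (N2H4·H2O, KOH, diethylene glycol, 130 → 200 °C) would then take out the ketone. The fallback returns to the route at 20.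

Step 16: facial selectivity at the aldehyde may be poor, or C-9 may epimerise. The fallback sets C-11 by reagent control. It sets out from 21 by way of the step-16 mixture of 25 and the (11S)-epimer F5, which would be oxidised (Dess–Martin periodinane, NaHCO3, CH2Cl2) to the ketone F6. Corey–Bakshi–Shibata reduction with (S)-2-methyl-CBS-oxazaborolidine and BH3·SMe2 should, by the usual model, give the (11R)-alcohol. The fallback returns to the route at 25.

**Further compounds**
F1 | step 8 | dimethyl 2-[(5R)-6-methyl-4-methylidene-7-(trimethylsilyloxy)-5-[(trimethylsilyloxy)methyl]oct-6-enylidene]propanedioate (enol silane as E/Z mixture) | CC(O[Si](C)(C)C)=C(C)[C@H](CO[Si](C)(C)C)C(=C)CCC=C(C(=O)OC)C(=O)OC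
F2 | step 11 | allylic diol: C-3 carbinol and C-19 carbinol of 16 with the C-1 enol ether to O-11 intact | C=C1CC[C@@H]2[C@](C)(CO)[C@H](O)C=C3OC[C@H]1[C@@]23C
F3 | step 11 | 3,19-O-isopropylidene acetal of F2 | C=C1CC[C@@H]2[C@]4(C)COC(C)(C)O[C@@H]4C=C3OC[C@H]1[C@@]23C
F4 | step 11 | 1-oxo derivative of 20 (3,19-O-isopropylidene acetal, free 11-hydroxyl) | C=C1CC[C@@H]2[C@]3(C)COC(C)(C)O[C@@H]3CC(=O)[C@@]2(C)[C@@H]1CO
F5 | step 16 | (11S)-epimer of 25 | C=C1CC[C@@H]2[C@]3(C)COC(C)(C)O[C@@H]3CC[C@@]2(C)[C@@H]1[C@@H](O)CC(=C)C(=O)OCC=C
F6 | step 16 | C-11 ketone of 25 | C=C1CC[C@@H]2[C@]3(C)COC(C)(C)O[C@@H]3CC[C@@]2(C)[C@@H]1C(=O)CC(=C)C(=O)OCC=C
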